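**Retrosynthetic overview**
1. The C3 ester is disconnected last: bis-silylated caffeic acid plus the 1-O-silyl ether of eudesm-4(15)-ene-1β,3β,8α-triol.
2. Ring A (O1, O3, C4=C15, trans H5) comes from a 1β-hydroxy-4-en-3-one: Li/NH3 sets H5 and gives the C3–C4 enolate for aminomethylation, the same pot and a second Li/NH3 reduction set C7, C8 and C3, and a Cope elimination makes C4=C15.
3. Feature used: O3 and O8 are 1,6-related through C4–C5–C6–C7, the pattern left when two enone β-carbons are joined, and C10 is the prochiral carbon of a 4,4-disubstituted cyclohexadienone. The key disconnection is therefore C5–C6, an enantioselective reductive coupling of the side-chain enone β-carbon (C6) with one dienone β-carbon (C5).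
4. Ring order: ring A is the arene of p-cresol (dearomatizing allylation); ring B is closed in the key step. The precursor follows by alkene cleavage, Nozaki–Hiyama–Kishi vinylation and oxidation.
5. O1 is introduced through the enone left in ring A (epoxidation, dehydrogenation, reductive opening).

Key step: step 7

**Conventions and remarks**
- Decalin intermediates carry eudesmane numbers (C14 = methyl on C10, C15 = methylene carbon on C4); β is the face of C14.
- Remark on the chemistry: C7 is carried through the key step with a 2-methoxypropan-2-yl group instead of isopropyl. The ether oxygen gives the Lewis acid a second binding site on the side-chain enone. Its later loss as methanol turns the ring B ketone into an isopropylidene enone, so C7 is no stereocenter until it is set by axial protonation in the trans-fused series (step 13). An α-isopropyl ketone is too weakly biased toward the equatorial epimer for equilibration to fix C7.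
- Assumption: the sense of induction of the chiral scandium complex cannot be predicted; the ligand antipode is chosen so that 10 has the C10 configuration of the target.

**Route**

Step 1
Reactants: 1 p-cresol; 2 allyltrimethylsilane
Product: 3 4-allyl-4-methylcyclohexa-2,5-dien-1-one
Conditions: PhI(OAc)2, (CF3)2CHOH, 0 °C
Reagents that add atoms: none
Why: Oxidative Hosomi–Sakurai dearomatization: the hypervalent iodine reagent oxidizes the phenol to a phenoxenium-type species that the fluorinated alcohol stabilizes long enough for the allylsilane to attack the para carbon, giving the achiral 4,4-disubstituted dienone.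

Step 2
Reactants: 3 4-allyl-4-methylcyclohexa-2,5-dien-1-one
Product: 4 2-(1-methyl-4-oxocyclohexa-2,5-dien-1-yl)acetaldehyde
Conditions: OsO4 (2 mol %), NaIO4, 2,6-lutidine, dioxane/H2O, rt
Reagents that add atoms: sodium periodate, [Na+].[O-]I(=O)(=O)=O (oxygen donor by way of catalytic OsO4)
Why: Lemieux–Johnson cleavage: osmylation picks the electron-rich terminal alkene over the two electron-poor dienone alkenes and periodate cleaves the diol to the aldehyde.

Step 3
Reactants: 5 3-hydroxy-3-methylbutan-2-one
Product: 6 3-methoxy-3-methylbutan-2-one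
Conditions: Me3OBF4, 1,8-bis(dimethylamino)naphthalene, CH2Cl2, rt
Reagents that add atoms: trimethyloxonium tetrafluoroborate, C[O+](C)C.F[B-](F)(F)F
Why: O-Methylation with Meerwein's salt and a non-nucleophilic proton scavenger alkylates the hindered tertiary hydroxyl without forming an enolate.

Step 4
Reactants: 6 3-methoxy-3-methylbutan-2-one
Product: 7 3-methoxy-3-methylbut-1-en-2-yl trifluoromethanesulfonate
Conditions: KN(SiMe3)2, THF, −78 °C; PhNTf2, −78 °C to rt
Reagents that add atoms: N-phenylbis(trifluoromethanesulfonimide), O=S(=O)(N(c1ccccc1)S(=O)(=O)C(F)(F)F)C(F)(F)F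
Why: The ketone can enolize only toward its methyl group, so O-triflation of the potassium enolate gives the 1,1-disubstituted vinyl triflate as one regioisomer.

Step 5
Reactants: 4 2-(1-methyl-4-oxocyclohexa-2,5-dien-1-yl)acetaldehyde; 7 3-methoxy-3-methylbut-1-en-2-yl trifluoromethanesulfonate
Product: 8 4-[2-hydroxy-3-(2-methoxypropan-2-yl)but-3-en-1-yl]-4-methylcyclohexa-2,5-dien-1-one (racemic carbinol)
Conditions: CrCl2 (4 equiv), NiCl2 (2 mol %), DMF, rt
Reagents that add atoms: none
Why: Nozaki–Hiyama–Kishi coupling: nickel inserts into the vinyl triflate and passes the vinyl group to chromium, and the vinylchromium species adds to the aldehyde but not to the dienone; the racemic carbinol is oxidized in the next step.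

Step 6
Reactants: 8 4-[2-hydroxy-3-(2-methoxypropan-2-yl)but-3-en-1-yl]-4-methylcyclohexa-2,5-dien-1-one
Product: 9 4-[3-(2-methoxypropan-2-yl)-2-oxobut-3-en-1-yl]-4-methylcyclohexa-2,5-dien-1-one
Conditions: Dess–Martin periodinane, NaHCO3, CH2Cl2, 0 °C to rt
Reagents that add atoms: none
Why: Dess–Martin oxidation of the secondary allylic alcohol under buffered neutral conditions gives the α-methylene ketone without touching the dienone or the tertiary ether.

Step 7
Reactants: 9 4-[3-(2-methoxypropan-2-yl)-2-oxobut-3-en-1-yl]-4-methylcyclohexa-2,5-dien-1-one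
Product: 10 cis-fused 7-(2-methoxypropan-2-yl)-10-methyldecal-1-ene-3,8-dione (5β-H; 10β-CH3; C7 epimers)
Conditions: Ru(bpy)3(PF6)2 (2 mol %), Sc(OTf)3 (10 mol %), iPr-PyBox (12 mol %, enantiomer giving 10), Hantzsch ester (1.5 equiv), MeCN, 450 nm LEDs, −20 °C
Reagents that add atoms: none
Why: Proposed new method: the excited divalent ruthenium complex is quenched by the Hantzsch ester and the resulting reductant passes one electron to the side-chain enone, which is the easier acceptor because its carbonyl and methoxy oxygens chelate trivalent scandium; the chelate also holds the enone s-trans, so the radical anion has its spin at C6 on the same side of the C7–C8 enolate as C9 and closes ring B by 6-exo-trig attack on C5 of one dienone alkene. The α-keto radical at C4 then takes a hydrogen atom (or an electron and a proton) from the dihydropyridine and the scandium enolate is protonated at C7, so the net change is one C–C bond and two hydrogens. The closest known reactions are the photoredox and samarium diiodide reductive cyclizations of tethered bis-enones (racemic) and chiral Lewis acid control of photogenerated enone radical anions and of radical conjugate additions; an enantioselective desymmetrizing version on a cyclohexadienone has not been shown. C10 is fixed by which enantiotopic dienone alkene is attacked, the one selectivity the route needs from this step, and it must come from the PyBox ligand sphere around the chelated radical, which sits one CH2 from the prochiral carbon in a chair-like transition state. C5 follows from the short tether, which reaches only the dienone face that carries C9 (cis fusion), and C7 is formed by unselective protonation and is erased in step 8. Reduction of the dienone or of the product enone is disfavoured because neither is chelated.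

Step 8
Reactants: 10 cis-fused 7-(2-methoxypropan-2-yl)-10-methyldecal-1-ene-3,8-dione
Product: 11 cis-fused 7-isopropylidene-10-methyldecal-1-ene-3,8-dione (5β-H; 10β-CH3)
Conditions: DBU, toluene, 80 °C
Reagents that add atoms: none
Why: E1cB loss of methanol from the β-methoxy ketone under equilibrating amine base gives the conjugated tetrasubstituted isopropylidene enone, which removes the uncontrolled C7 center and leaves ring B with no position that can be dehydrogenated or readily epoxidized.

Step 9
Reactants: 11 cis-fused 7-isopropylidene-10-methyldecal-1-ene-3,8-dione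
Product: 12 cis-fused 1β,2β-epoxy-7-isopropylidene-10-methyldecalin-3,8-dione
Conditions: t-BuOOH (anhydrous), DBU, CH2Cl2, 0 °C to rt
Reagents that add atoms: tert-butyl hydroperoxide, CC(C)(C)OO
Why: Weitz–Scheffer epoxidation: the bulky peroxide anion adds only to the disubstituted C1=C2 enone and attacks C1 axially on the convex β face of the cis-fused bicycle (anti to C9, the α face being covered by ring B), as expected for a cis-fused enone of this type, so O1 is β.

Step 10
Reactants: 12 cis-fused 1β,2β-epoxy-7-isopropylidene-10-methyldecalin-3,8-dione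
Product: 13 1β,2β-epoxy-7-isopropylidene-10-methyldecal-4-ene-3,8-dione
Conditions: IBX, 4-methoxypyridine N-oxide, DMSO, 25–40 °C
Reagents that add atoms: none
Why: IBX dehydrogenation through the ketone enol, which can form only toward C4 because C2 is an oxirane carbon, removes H4 and H5 and so erases the cis C5 center, while the ring B enone has no hydrogen on C10 to lose.

Step 11
Reactants: 13 1β,2β-epoxy-7-isopropylidene-10-methyldecal-4-ene-3,8-dione
Product: 14 1β-hydroxy-7-isopropylidene-10-methyldecal-4-ene-3,8-dione
Conditions: (PhSe)2, NaBH4 (no excess), EtOH; AcOH; 0 °C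
Reagents that add atoms: none
Why: Reductive opening of the α,β-epoxy ketone by the phenylselenide–borate reagent: selenide attacks C2, a second selenide removes selenium to leave the enolate, and protonation gives the β-hydroxy ketone with the C1–O bond and its β configuration untouched.

Step 12
Reactants: 14 1β-hydroxy-7-isopropylidene-10-methyldecal-4-ene-3,8-dione
Product: 15 7-isopropylidene-10-methyl-1β-(triethylsilyloxy)decal-4-ene-3,8-dione
Conditions: Et3SiCl, imidazole, DMF, rt
Reagents that add atoms: chlorotriethylsilane, CC[Si](Cl)(CC)CC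
Why: Silylation of the secondary hydroxyl protects the β-hydroxy enone from dehydration, keeps an alkoxide out of the enolate chemistry of step 13 and removes O1 from the acylation of step 18.

Step 13
Reactants: 15 7-isopropylidene-10-methyl-1β-(triethylsilyloxy)decal-4-ene-3,8-dione
Product: 17 trans-fused 4α-(dimethylaminomethyl)-7β-isopropyl-10-methyl-1β-(triethylsilyloxy)decalin-3,8-dione, via dilithium bis-enolate 16 (not isolated)
Conditions: Li (6 equiv), NH3 (l)/THF, t-BuOH (2.0 equiv), −78 °C; isoprene; NH3 evaporated; CH2=NMe2+ I− (1.1 equiv), THF, −78 to −40 °C; AcOH, −78 °C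
Reagents that add atoms: N,N-dimethylmethyleneiminium iodide (Eschenmoser's salt), C=[N+](C)C.[I-]
Why: Dissolving-metal reduction of both enones followed by a Mannich reaction: the ring A enone takes its β-proton axially at C5 to give the trans-fused C3–C4 enolate, the ring B enone is protonated at C11 and held as the C7–C8 enolate, Eschenmoser's salt alkylates only the less hindered C4 enolate (from the α face, away from the axial C10 methyl), and the acid quench at −78 °C protonates C7 axially on the α face so that isopropyl ends up β and equatorial.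

Step 14
Reactants: 17 trans-fused 4α-(dimethylaminomethyl)-7β-isopropyl-10-methyl-1β-(triethylsilyloxy)decalin-3,8-dione (used crude)
Product: 18 trans-fused 4α-(dimethylaminomethyl)-7β-isopropyl-10-methyl-1β-(triethylsilyloxy)decalin-3β,8α-diol
Conditions: Li, NH3 (l)/THF/EtOH, −78 °C, inverse addition of 17; NH4Cl
Reagents that add atoms: none
Why: Dissolving-metal reduction of the two ketones gives the more stable equatorial alcohols (3β and 8α) and is faster than enolization, so C7 is not epimerized, whereas a hydride reagent would approach C8 anti to the 1,3-diaxial C10 methyl and give the axial 8β alcohol.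

Step 15
Reactants: 18 trans-fused 4α-(dimethylaminomethyl)-7β-isopropyl-10-methyl-1β-(triethylsilyloxy)decalin-3β,8α-diol
Product: 19 N-oxide of 18
Conditions: mCPBA (1.05 equiv), CH2Cl2, 0 °C; filtration through basic Al2O3
Reagents that add atoms: 3-chloroperbenzoic acid, O=C(OO)c1cccc(Cl)c1
Why: The tertiary amine is the only site the peracid can oxidize, since the molecule has no alkene at this stage.

Step 16
Reactants: 19 N-oxide of 18
Product: 20 1-O-triethylsilyl eudesm-4(15)-ene-1β,3β,8α-triol
Conditions: DMSO/THF, 80 °C
Reagents that add atoms: none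
Why: Cope elimination: the N-oxide removes the only β-hydrogen it can reach (H4) through a five-membered syn transition state and gives the exocyclic C4=C15 alkene without base and without an α-methylene ketone intermediate.

Step 17
Reactants: 21 caffeic acid
Product: 23 (E)-3-[3,4-bis(tert-butyldimethylsilyloxy)phenyl]prop-2-enoic acid, via tris-silylated caffeate 22 (not isolated)
Conditions: t-BuMe2SiCl (3.3 equiv), imidazole, DMF, rt; then AcOH/THF/H2O, rt
Reagents that add atoms: tert-butyldimethylsilyl chloride, CC(C)(C)[Si](C)(C)Cl
Why: Exhaustive silylation followed by mild hydrolysis of the labile silyl ester leaves both phenols protected and the acid free.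

Step 18
Reactants: 20 1-O-triethylsilyl eudesm-4(15)-ene-1β,3β,8α-triol; 23 (E)-3-[3,4-bis(tert-butyldimethylsilyloxy)phenyl]prop-2-enoic acid
Product: 24 3-O-[(E)-3,4-bis(tert-butyldimethylsilyloxy)cinnamoyl] 1-O-triethylsilyl eudesm-4(15)-ene-1β,3β,8α-triol
Conditions: 23 (1.05 equiv), EDC·HCl, DMAP (0.1 equiv), CH2Cl2, −20 to 0 °C
Reagents that add atoms: none
Why: Steglich esterification with one equivalent of acid at low temperature should acylate the allylic equatorial C3 hydroxyl, flanked by a CH2 and the sp2 C4, in preference to the C8 hydroxyl, flanked by the isopropyl-bearing C7, while O1 is silylated.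

Step 19
Reactants: 24 3-O-[(E)-3,4-bis(tert-butyldimethylsilyloxy)cinnamoyl] 1-O-triethylsilyl eudesm-4(15)-ene-1β,3β,8α-triol
Product: 25 3-O-(E)-caffeoyl eudesm-4(15)-ene-1β,3β,8α-triol (CNP0264533.1)
Conditions: HF·pyridine, pyridine/THF, 0 °C to rt
Reagents that add atoms: none
Why: Fluoride cleaves the two aryl silyl ethers and the triethylsilyl ether under buffered, mildly acidic conditions that neither hydrolyze nor shift the allylic ester and do not expose the catechol to base.

**Compound list**
1 | p-cresol | Cc1ccc(O)cc1 | starting material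
2 | allyltrimethylsilane | C=CC[Si](C)(C)C | starting material
3 | 4-allyl-4-methylcyclohexa-2,5-dien-1-one | C=CCC1(C)C=CC(=O)C=C1 | intermediate
4 | 2-(1-methyl-4-oxocyclohexa-2,5-dien-1-yl)acetaldehyde | O=CCC1(C)C=CC(=O)C=C1 | intermediate
5 | 3-hydroxy-3-methylbutan-2-one | CC(=O)C(C)(C)O | starting material
6 | 3-methoxy-3-methylbutan-2-one | CC(=O)C(C)(C)OC | intermediate
7 | 3-methoxy-3-methylbut-1-en-2-yl trifluoromethanesulfonate | C=C(OS(=O)(=O)C(F)(F)F)C(C)(C)OC | intermediate
8 | 4-[2-hydroxy-3-(2-methoxypropan-2-yl)but-3-en-1-yl]-4-methylcyclohexa-2,5-dien-1-one (racemic) | C=C(C(C)(C)OC)C(O)CC1(C)C=CC(=O)C=C1 | intermediate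
9 | 4-[3-(2-methoxypropan-2-yl)-2-oxobut-3-en-1-yl]-4-methylcyclohexa-2,5-dien-1-one (key-step precursor) | C=C(C(C)(C)OC)C(=O)CC1(C)C=CC(=O)C=C1 | intermediate
10 | cis-fused 7-(2-methoxypropan-2-yl)-10-methyldecal-1-ene-3,8-dione (5β-H, 10β-CH3, C7 epimers) | O=C1C=C[C@]2(C)CC(=O)C(C(C)(C)OC)C[C@@H]2C1 | intermediate
11 | cis-fused 7-isopropylidene-10-methyldecal-1-ene-3,8-dione | O=C1C=C[C@]2(C)CC(=O)C(=C(C)C)C[C@@H]2C1 | intermediate
12 | cis-fused 1β,2β-epoxy-7-isopropylidene-10-methyldecalin-3,8-dione | O=C1[C@H]3O[C@H]3[C@]2(C)CC(=O)C(=C(C)C)C[C@@H]2C1 | intermediate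
13 | 1β,2β-epoxy-7-isopropylidene-10-methyldecal-4-ene-3,8-dione | O=C1[C@H]3O[C@H]3[C@]2(C)CC(=O)C(=C(C)C)CC2=C1 | intermediate
14 | 1β-hydroxy-7-isopropylidene-10-methyldecal-4-ene-3,8-dione | O=C1C[C@@H](O)[C@]2(C)CC(=O)C(=C(C)C)CC2=C1 | intermediate
15 | 7-isopropylidene-10-methyl-1β-(triethylsilyloxy)decal-4-ene-3,8-dione | O=C1C[C@@H](O[Si](CC)(CC)CC)[C@]2(C)CC(=O)C(=C(C)C)CC2=C1 | intermediate
16 | dilithium 3,8-bis-enolate (C3=C4 and C7=C8), trans-fused, 1β-OSiEt3 | [Li]OC=1C[C@@H](O[Si](CC)(CC)CC)[C@]2(C)CC(O[Li])=C(C(C)C)C[C@H]2C=1 | intermediate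
17 | trans-fused 4α-(dimethylaminomethyl)-7β-isopropyl-10-methyl-1β-(triethylsilyloxy)decalin-3,8-dione | O=C1C[C@@H](O[Si](CC)(CC)CC)[C@]2(C)CC(=O)[C@@H](C(C)C)C[C@H]2[C@@H]1CN(C)C | intermediate
18 | trans-fused 4α-(dimethylaminomethyl)-7β-isopropyl-10-methyl-1β-(triethylsilyloxy)decalin-3β,8α-diol | O[C@H]1C[C@@H](O[Si](CC)(CC)CC)[C@]2(C)C[C@H](O)[C@@H](C(C)C)C[C@H]2[C@@H]1CN(C)C | intermediate
19 | N-oxide of 18 | O[C@H]1C[C@@H](O[Si](CC)(CC)CC)[C@]2(C)C[C@H](O)[C@@H](C(C)C)C[C@H]2[C@@H]1C[N+](C)(C)[O-] | intermediate
20 | 1-O-triethylsilyl eudesm-4(15)-ene-1β,3β,8α-triol | C=C1[C@@H](O)C[C@@H](O[Si](CC)(CC)CC)[C@]2(C)C[C@H](O)[C@@H](C(C)C)C[C@@H]12 | intermediate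
21 | caffeic acid | O=C(O)/C=C/c1ccc(O)c(O)c1 | starting material
22 | tert-butyldimethylsilyl (E)-3-[3,4-bis(tert-butyldimethylsilyloxy)phenyl]prop-2-enoate | CC(C)(C)[Si](C)(C)OC(=O)/C=C/c1ccc(O[Si](C)(C)C(C)(C)C)c(O[Si](C)(C)C(C)(C)C)c1 | intermediate
23 | (E)-3-[3,4-bis(tert-butyldimethylsilyloxy)phenyl]prop-2-enoic acid | O=C(O)/C=C/c1ccc(O[Si](C)(C)C(C)(C)C)c(O[Si](C)(C)C(C)(C)C)c1 | intermediate
24 | 3-O-[(E)-3,4-bis(tert-butyldimethylsilyloxy)cinnamoyl] 1-O-triethylsilyl eudesm-4(15)-ene-1β,3β,8α-triol | C=C1[C@@H](OC(=O)/C=C/c2ccc(O[Si](C)(C)C(C)(C)C)c(O[Si](C)(C)C(C)(C)C)c2)C[C@@H](O[Si](CC)(CC)CC)[C@]2(C)C[C@H](O)[C@@H](C(C)C)C[C@@H]12 | intermediate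
25 | 3-O-(E)-caffeoyl eudesm-4(15)-ene-1β,3β,8α-triol (CNP0264533.1) | C=C1[C@@H](OC(=O)/C=C/c2ccc(O)c(O)c2)C[C@@H](O)[C@]2(C)C[C@H](O)[C@@H](C(C)C)C[C@@H]12 | target

**Step count**
Total: 19 steps. Longest linear sequence: 16 steps (1, 2, 5–16, 18, 19).

**Steps most likely to fail**

1. Step 7 (Proposed new method). The chiral scandium complex may discriminate poorly between the two enantiotopic dienone alkenes, the electron may go to the dienone instead, or the radical anion may be reduced further or oligomerize before it cyclizes. Fallback, from 9 back to 11: the cyclization is run without asymmetric induction under known photoredox conditions for tethered bis-enones (Ru(bpy)3Cl2, i-Pr2NEt, HCO2H, MeCN, visible light), which should give the racemic cis-fused dione F1. DBU then eliminates methanol to give the racemic isopropylidene enone F2. Preparative chromatography on a chiral stationary phase separates 11 from its antipode, the ent-isopropylidene enone F3, which is discarded.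

2. Step 13. The two enolates may not be told apart (aminomethylation at C7 as well as C4), proton exchange may scramble the enolate positions before trapping, or the protonation at C7 may lack facial selectivity. Fallback, from 15 back to 17: the enolates are separated as neutral silyl enol ethers. After the same Li/NH3 reduction the mixture is quenched with Me3SiCl/Et3N to give the bis(trimethylsilyl enol ether) F4. Eschenmoser's salt in CH2Cl2 then reacts only with the less hindered ring A enol ether (Mukaiyama-type Mannich reaction) to give the ring B silyl enol ether amino ketone F5. Bu4NF/AcOH at −78 °C releases and protonates the C7–C8 enolate to give 17.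

3. Step 18. The acylating agent may not discriminate well enough between the C3 and C8 hydroxyls, giving the C8 ester and the diester. Fallback, from 18 back to 24: the acylation is moved before the elimination. In 18 the dimethylamino group sits 1,3 to O3 and can act as internal base and acyl-transfer relay, so 23 with EDC·HCl and no DMAP should give the C3 amino ester F6. mCPBA then gives the amino ester N-oxide F7, and Cope elimination at 80 °C gives 24.

**Further compounds**
F1 | step 7 | racemic cis-fused 7-(2-methoxypropan-2-yl)-10-methyldecal-1-ene-3,8-dione | O=C1C=C[C@]2(C)CC(=O)C(C(C)(C)OC)C[C@@H]2C1.O=C1C=C[C@@]2(C)CC(=O)C(C(C)(C)OC)C[C@H]2C1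
F2 | step 7 | racemic cis-fused 7-isopropylidene-10-methyldecal-1-ene-3,8-dione | O=C1C=C[C@]2(C)CC(=O)C(=C(C)C)C[C@@H]2C1.O=C1C=C[C@@]2(C)CC(=O)C(=C(C)C)C[C@H]2C1
F3 | step 7 | ent-11 (5α-H, 10α-CH3 antipode of the isopropylidene enone) | O=C1C=C[C@@]2(C)CC(=O)C(=C(C)C)C[C@H]2C1
F4 | step 13 | trans-fused 3,8-bis(trimethylsilyloxy)-3,7-diene (C3=C4 and C7=C8), 7-isopropyl, 1β-OSiEt3 | C[Si](C)(C)OC=1C[C@@H](O[Si](CC)(CC)CC)[C@]2(C)CC(O[Si](C)(C)C)=C(C(C)C)C[C@H]2C=1
F5 | step 13 | trans-fused 4α-(dimethylaminomethyl)-3-oxo-8-(trimethylsilyloxy)-7-ene, 7-isopropyl, 1β-OSiEt3 | O=C1C[C@@H](O[Si](CC)(CC)CC)[C@]2(C)CC(O[Si](C)(C)C)=C(C(C)C)C[C@H]2[C@@H]1CN(C)C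
F6 | step 18 | 3-O-[(E)-3,4-bis(tert-butyldimethylsilyloxy)cinnamoyl] derivative of 18 | O=C(/C=C/c1ccc(O[Si](C)(C)C(C)(C)C)c(O[Si](C)(C)C(C)(C)C)c1)O[C@H]1C[C@@H](O[Si](CC)(CC)CC)[C@]2(C)C[C@H](O)[C@@H](C(C)C)C[C@H]2[C@@H]1CN(C)C
F7 | step 18 | N-oxide of F6 | O=C(/C=C/c1ccc(O[Si](C)(C)C(C)(C)C)c(O[Si](C)(C)C(C)(C)C)c1)O[C@H]1C[C@@H](O[Si](CC)(CC)CC)[C@]2(C)C[C@H](O)[C@@H](C(C)C)C[C@H]2[C@@H]1C[N+](C)(C)[O-]
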